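The numbering follows the target: C1 is the quaternary oxirane carbon carrying C7H2O, C2 bears the acetate, C3 the benzoate, C4=C5 is the alkene and C6 the oxirane CH. The key step exploits that, within the six-membered ring, the chain C6–C1(C7)–C2–C3 is a C-branched L-tartaric unit whose two oxygenated end carbons are bridged by the cis alkene C4=C5. The ring is therefore opened at C3–C4 and C5–C6. One chromium/nickel operation joins (Z)-1,2-diiodoethene to both formyl groups of a trans-dioxolane dialdehyde that already holds O1, O2 and C7, closing the cyclohexene and creating the C3 and C6 carbinols, which are adjusted afterwards.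

Key step: step 4

Assumption: 4-methoxybenzyl chloromethyl ether (2) and (Z)-1,2-diiodoethene (7) are taken as purchasable reagents of limited shelf life and would be used freshly.

Stereochemical remark: the key step should place O3 cis to O2 and O6 cis to O1. C3 is therefore inverted once (step 5). Ring closure by O1 needs a leaving group trans to O1, so C6 is reset by oxidation–reduction (steps 6–7) and inverted again in step 13.

Design remark: the trans-dioxolane is kept through the key step because it holds the two formyl groups gauche and rules out lactol formation; O7 travels as a PMB ether, inert to Cr/Ni and removable oxidatively.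

Step 1
Reactants: 1 dimethyl 2,3-O-isopropylidene-L-tartrate; 2 4-methoxybenzyl chloromethyl ether
Product: 4 dimethyl (4R,5R)-4-[(4-methoxybenzyloxy)methyl]-2,2-dimethyl-1,3-dioxolane-4,5-dicarboxylate, via lithium enolate 3 (not isolated)
Conditions: LDA, THF–HMPA, −78 °C; then 2, −78 °C
Reagents that add atoms: 4-methoxybenzyl chloromethyl ether (2), COc1ccc(COCCl)cc1
Why: Ester-enolate alkylation with a reactive α-chloro ether: the β-oxygen of the dioxolane lies in the enolate plane and is not expelled at −78 °C, and this enolate is known to take up electrophiles on the face that keeps the two ester groups trans, so C1 is re-formed with retention under control of C2.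

Step 2
Reactants: 4 dimethyl (4R,5R)-4-[(4-methoxybenzyloxy)methyl]-2,2-dimethyl-1,3-dioxolane-4,5-dicarboxylate
Product: 5 [(4R,5S)-4-[(4-methoxybenzyloxy)methyl]-2,2-dimethyl-1,3-dioxolane-4,5-diyl]dimethanol
Conditions: LiAlH4, THF, 0 °C to rt
Reagents that add atoms: none
Why: Lithium aluminium hydride reduction of both esters to primary alcohols; the ketal and the benzyl-type ether are inert and neither stereocentre is touched.

Step 3
Reactants: 5 [(4R,5S)-4-[(4-methoxybenzyloxy)methyl]-2,2-dimethyl-1,3-dioxolane-4,5-diyl]dimethanol
Product: 6 (4R,5R)-4-[(4-methoxybenzyloxy)methyl]-2,2-dimethyl-1,3-dioxolane-4,5-dicarbaldehyde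
Conditions: Dess–Martin periodinane, pyridine, CH2Cl2, 0 °C to rt; filtered, dried azeotropically, used at once
Reagents that add atoms: none
Why: Dess–Martin oxidation of both primary alcohols under near-neutral conditions; a lactol (and so a lactone) cannot form because it would be a trans-fused bicyclo[3.3.0] system, the C1 formyl group has no α-hydrogen, and C2 is not exposed to strong base.

Step 4
Reactants: 6 (4R,5R)-4-[(4-methoxybenzyloxy)methyl]-2,2-dimethyl-1,3-dioxolane-4,5-dicarbaldehyde; 7 (Z)-1,2-diiodoethene
Product: 9 (3aS,4S,7S,7aS)-3a-[(4-methoxybenzyloxy)methyl]-2,2-dimethyl-3a,4,7,7a-tetrahydro-1,3-benzodioxole-4,7-diol (route numbering 1S,2S,3S,6S; O3 cis to O2, O6 cis to O1), via iodoalkenyl carbinol aldehyde 8 (not isolated)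
Conditions: CrCl2 (10 equiv), NiCl2 (cat.), degassed DMSO–THF, rt; 7 (1.05 equiv) added by syringe pump, ca. 0.01 M
Reagents that add atoms: (Z)-1,2-diiodoethene (7), I/C=C\I
Why: Proposed new method: Ni(0), generated from NiCl2 by Cr(II), inserts into one C–I bond of 7 and hands the alkenyl group to chromium(III); this (Z)-2-iodoalkenylchromium reagent adds to the less hindered formyl group (C3) of 6 to give alkoxide 8, whose remaining C–I bond is activated in the same way and adds to the neopentylic C6 formyl group. The closest known chemistry is the Nozaki–Hiyama–Kishi alkenyl iodide–aldehyde coupling, established separately between and within molecules but not as a twofold annulation with a 1,2-dimetalloethene equivalent. The six-membered ring closes in a 6-exo-trig mode, helped by the cis alkene and by the trans-dioxolane, which holds C3 and C6 gauche and cannot divert 8 into a lactol because that would be a trans-fused bicyclo[3.3.0] system. C3 is set in the open-chain addition by Felkin–Anh control from C2 (alkenyl anti to C2–O2, carbonyl oxygen beside C1), which places O3 cis to O2. C6 is set in the cyclisation by C1: the forming ring holds C5 anti to C1–O1 and the carbonyl oxygen should turn away from the axial C7 arm, which places O6 cis to O1. The step needs ring closure to outrun a second intermolecular addition and loss of metal iodide from the iodoalkenyl metal to give acetylene; slow addition of 7 at high dilution and the syn arrangement of metal and iodine on the Z alkene, the geometry least prone to β-elimination, are relied on for this.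

Step 5
Reactants: 9 cyclohexene-3,6-diol acetonide (1S,2S,3S,6S)
Product: 10 (1S,2S,3R,6S)-3-O-benzoate: 9 with C3 inverted and benzoylated (O3 trans to O2), C6–OH unchanged
Conditions: PhCO2H, PPh3, DIAD (1.2 equiv each), toluene–THF, −20 °C to rt
Reagents that add atoms: benzoic acid, O=C(O)c1ccccc1
Why: Mitsunobu esterification: benzoate displaces the C3 oxyphosphonium ion by SN2 with inversion, so that O3 becomes trans to O2, while the C6 hydroxyl is neopentylic (next to quaternary C1) and should not be displaced, and the trans-fused dioxolane keeps the ring from folding for transannular ether formation.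

Step 6
Reactants: 10 (1S,2S,3R,6S)-3-O-benzoate
Product: 11 (1R,2S,3R)-enone: C6 ketone conjugated with C4=C5, carrying the 3-O-benzoate, the 1,2-O-isopropylidene group and the 7-O-PMB ether
Conditions: Dess–Martin periodinane, CH2Cl2, 0 °C to rt
Reagents that add atoms: none
Why: Dess–Martin oxidation of the hindered allylic alcohol to the enone removes the C6 stereocentre without touching the benzoate, the ketal or the PMB ether.

Step 7
Reactants: 11 (1R,2S,3R)-enone
Product: 12 (1S,2S,3R,6R)-allylic alcohol: as 10 but with C6–OH trans to O1
Conditions: NaBH4, CeCl3·7H2O, MeOH, −78 °C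
Reagents that add atoms: none
Why: Luche 1,2-reduction: in the half-chair fixed by the trans-fused dioxolane the C7 arm on C1 is axial, so hydride should enter C6 on the opposite face (axial attack) and the new hydroxyl should be pseudo-equatorial and trans to O1.

Step 8
Reactants: 12 (1S,2S,3R,6R)-allylic alcohol
Product: 13 (1R,2S,3R,6R)-6-O-methanesulfonate of 12
Conditions: MsCl, Et3N, CH2Cl2, −20 to 0 °C
Reagents that add atoms: methanesulfonyl chloride, CS(=O)(=O)Cl
Why: Sulfonylation through sulfene tolerates the hindered neopentylic alcohol and keeps the configuration at C6; the allylic mesylate is deactivated towards ionisation by the oxygenated carbons on both sides.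

Step 9
Reactants: 13 (1R,2S,3R,6R)-6-O-methanesulfonate
Product: 14 (1R,2S,3R,6R)-primary alcohol: 13 without the PMB group (free C7–OH)
Conditions: DDQ, CH2Cl2–pH 7 buffer, 0 °C to rt
Reagents that add atoms: none
Why: Oxidative cleavage of the 4-methoxybenzyl ether by DDQ (hydride abstraction, then hydrolysis of the oxocarbenium ion); esters, mesylate, ketal and the electron-poor alkene are inert.

Step 10
Reactants: 14 (1R,2S,3R,6R)-primary alcohol
Product: 15 (1R,2S,3R,6R)-3,7-di-O-benzoyl-1,2-O-isopropylidene-6-O-mesyl compound
Conditions: BzCl, pyridine, DMAP (cat.), CH2Cl2, 0 °C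
Reagents that add atoms: benzoyl chloride, O=C(Cl)c1ccccc1
Why: Acylation of the primary alcohol with benzoyl chloride under nucleophilic catalysis; no other hydroxyl is free.

Step 11
Reactants: 15 (1R,2S,3R,6R)-3,7-di-O-benzoyl-1,2-O-isopropylidene-6-O-mesyl compound
Product: 16 (1R,2S,3R,6R)-1,2-diol: 15 without the isopropylidene group (tertiary C1–OH and secondary C2–OH free)
Conditions: TFA–H2O (9:1), CH2Cl2, 0 °C
Reagents that add atoms: none
Why: Acid-catalysed ketal hydrolysis, made easy by the strain of the trans-fused dioxolane; the benzoates and the deactivated mesylate should tolerate cold aqueous TFA.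

Step 12
Reactants: 16 (1R,2S,3R,6R)-1,2-diol
Product: 17 (1R,2S,3R,6R)-2-O-acetyl-3,7-di-O-benzoyl-6-O-mesyl compound with free tertiary C1–OH (trans to the mesylate)
Conditions: Ac2O, pyridine, CH2Cl2, 0 °C to rt
Reagents that add atoms: acetic anhydride, CC(=O)OC(C)=O
Why: Acetylation with acetic anhydride and pyridine is selective for the secondary C2 hydroxyl, the tertiary C1 hydroxyl being inert without forcing conditions.

Step 13
Reactants: 17 (1R,2S,3R,6R)-2-O-acetyl-3,7-di-O-benzoyl-6-O-mesyl compound
Product: 18 [(1S,2S,3R,6S)-2-acetoxy-3-(benzoyloxy)-7-oxabicyclo[4.1.0]hept-4-en-1-yl]methyl benzoate (target)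
Conditions: DBU, MeCN, 0 °C to rt
Reagents that add atoms: none
Why: Intramolecular Williamson etherification (hydroxy sulfonate to oxirane): after ring inversion the C1 oxygen and the C6 mesylate are trans-diaxial, O1 displaces the sulfonate with inversion at C6 so that the oxirane lies on the face of O1 (cis to O3, trans to O2), and the non-nucleophilic amidine base should leave the three esters intact.

Compound list
1 | dimethyl (4R,5R)-2,2-dimethyl-1,3-dioxolane-4,5-dicarboxylate (dimethyl 2,3-O-isopropylidene-L-tartrate) | COC(=O)[C@@H]1OC(C)(C)O[C@H]1C(=O)OC | starting material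
2 | 4-methoxybenzyl chloromethyl ether | COc1ccc(COCCl)cc1 | starting material
3 | lithium enolate of 1 (C1 trigonal, C2 stereocentre intact) | COC(=O)[C@@H]1OC(C)(C)OC1=C(OC)[O-].[Li+] | intermediate (not isolated)
4 | dimethyl (4R,5R)-4-[(4-methoxybenzyloxy)methyl]-2,2-dimethyl-1,3-dioxolane-4,5-dicarboxylate (ester groups trans) | COC(=O)[C@]1(COCc2ccc(OC)cc2)OC(C)(C)O[C@H]1C(=O)OC | intermediate
5 | [(4R,5S)-4-[(4-methoxybenzyloxy)methyl]-2,2-dimethyl-1,3-dioxolane-4,5-diyl]dimethanol | OC[C@]1(COCc2ccc(OC)cc2)OC(C)(C)O[C@H]1CO | intermediate
6 | (4R,5R)-4-[(4-methoxybenzyloxy)methyl]-2,2-dimethyl-1,3-dioxolane-4,5-dicarbaldehyde (formyl groups trans) | O=C[C@]1(COCc2ccc(OC)cc2)OC(C)(C)O[C@H]1C=O | intermediate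
7 | (Z)-1,2-diiodoethene | I/C=C\I | starting material
8 | iodoalkenyl carbinol aldehyde: 6 in which the formyl group on C2 has become an (S)-CH(OH)–CH=CHI (Z) unit, the C1 formyl group remaining; present as its chromium(III) alkoxide, drawn as the alcohol | O=C[C@]1(COCc2ccc(OC)cc2)OC(C)(C)O[C@H]1[C@@H](O)/C=C\I | intermediate (not isolated)
9 | (3aS,4S,7S,7aS)-3a-[(4-methoxybenzyloxy)methyl]-2,2-dimethyl-3a,4,7,7a-tetrahydro-1,3-benzodioxole-4,7-diol (route numbering 1S,2S,3S,6S; trans-fused acetonide on O1/O2, C3–OH cis to O2, C6–OH cis to O1) | CC1(C)O[C@H]2[C@@H](O)C=C[C@H](O)[C@]2(COCc2ccc(OC)cc2)O1 | intermediate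
10 | (1S,2S,3R,6S)-3-O-benzoate: 9 with C3 inverted and benzoylated, C6–OH cis to O1 | CC1(C)O[C@H]2[C@H](OC(=O)c3ccccc3)C=C[C@H](O)[C@]2(COCc2ccc(OC)cc2)O1 | intermediate
11 | (1R,2S,3R)-enone: C6 ketone conjugated with C4=C5; 3-O-benzoyl, 1,2-O-isopropylidene, 7-O-PMB | CC1(C)O[C@H]2[C@H](OC(=O)c3ccccc3)C=CC(=O)[C@]2(COCc2ccc(OC)cc2)O1 | intermediate
12 | (1S,2S,3R,6R)-allylic alcohol: as 10 but C6–OH trans to O1 | CC1(C)O[C@H]2[C@H](OC(=O)c3ccccc3)C=C[C@@H](O)[C@]2(COCc2ccc(OC)cc2)O1 | intermediate
13 | (1R,2S,3R,6R)-6-O-methanesulfonate of 12 | CC1(C)O[C@H]2[C@H](OC(=O)c3ccccc3)C=C[C@@H](OS(C)(=O)=O)[C@]2(COCc2ccc(OC)cc2)O1 | intermediate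
14 | (1R,2S,3R,6R)-primary alcohol: 13 without the PMB group | CC1(C)O[C@H]2[C@H](OC(=O)c3ccccc3)C=C[C@@H](OS(C)(=O)=O)[C@]2(CO)O1 | intermediate
15 | (1R,2S,3R,6R)-3,7-di-O-benzoyl-1,2-O-isopropylidene-6-O-mesyl compound | CC1(C)O[C@H]2[C@H](OC(=O)c3ccccc3)C=C[C@@H](OS(C)(=O)=O)[C@]2(COC(=O)c2ccccc2)O1 | intermediate
16 | (1R,2S,3R,6R)-1,2-diol: 3,7-di-O-benzoyl-6-O-mesyl compound with free C1–OH and C2–OH | O[C@H]1[C@H](OC(=O)c2ccccc2)C=C[C@@H](OS(C)(=O)=O)[C@@]1(O)COC(=O)c1ccccc1 | intermediate
17 | (1R,2S,3R,6R)-2-O-acetyl-3,7-di-O-benzoyl-6-O-mesyl compound with free tertiary C1–OH | CC(=O)O[C@H]1[C@H](OC(=O)c2ccccc2)C=C[C@@H](OS(C)(=O)=O)[C@@]1(O)COC(=O)c1ccccc1 | intermediate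
18 | [(1S,2S,3R,6S)-2-acetoxy-3-(benzoyloxy)-7-oxabicyclo[4.1.0]hept-4-en-1-yl]methyl benzoate | CC(=O)O[C@H]1[C@H](OC(=O)c2ccccc2)C=C[C@@H]2O[C@@]21COC(=O)c1ccccc1 | target

Total step count: 13
Longest linear sequence: 13 steps (1 to 18)

Steps most likely to fail

Step 4 (proposed new method). The iodoalkenyl metal species may lose metal iodide to give acetylene before it adds, or the second addition may take place between molecules, so that no ring is closed; facial selectivity at C3 may also be low. The fallback uses known chemistry and sets out from 6. Twofold addition of vinylmagnesium bromide (THF, −78 °C) should give the dienediol F1, and ring-closing metathesis (second-generation ruthenium benzylidene catalyst, CH2Cl2, 40 °C) should form the C4=C5 alkene with loss of ethene, coming back to the route at 9. Carbinol epimers formed alongside need not be discarded: a C6 epimer converges at 11 after steps 5 and 6, and a C3 epimer can be benzoylated directly with retention.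

Step 5. The Mitsunobu reaction may lose site selectivity between the two allylic hydroxyls, or suffer allylic transposition (SN2′) or anti elimination across C2–C3 in the phosphonium intermediate. The fallback sets out from 9 and separates activation from displacement. The less hindered C3 hydroxyl is sulfonylated (MsCl, 2,4,6-collidine, CH2Cl2, −30 °C) to the C3 methanesulfonate F2, and caesium benzoate (18-crown-6, toluene, 60 °C) then displaces it by SN2 with inversion, coming back to the route at 10.

Step 13. Acyl migration from O2 or O7 onto the tertiary alkoxide, or ester cleavage, may outrun the ring closure, which has to pass through a conformer with all four ring oxygens axial. The fallback sets out from 16, where no acetate is present. DBU in MeCN should close the oxirane to the hydroxy oxirane F3, and acetylation of its C2 hydroxyl (Ac2O, pyridine) then comes back to the route at 18.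

Further compounds
F1 | step 4 | dienediol: 6 with each formyl group converted into a CH(OH)–CH=CH2 unit (drawn as the epimer that leads to 9) | CC1(C)O[C@@H]([C@@H](O)C=C)[C@](COCc2ccc(OC)cc2)([C@@H](O)C=C)O1
F2 | step 5 | C3 methanesulfonate of 9 (C6–OH free) | CC1(C)O[C@H]2[C@@H](OS(C)(=O)=O)C=C[C@H](O)[C@]2(COCc2ccc(OC)cc2)O1
F3 | step 13 | hydroxy oxirane: 18 without the acetyl group (free C2–OH) | O[C@H]1[C@H](OC(=O)c2ccccc2)C=C[C@@H]2O[C@@]21COC(=O)c1ccccc1
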